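**Retrosynthetic overview**

1. The target comes from its tris-MOM ether by removal of the three phenol acetals; the C2 configuration is already in place.
2. Ring C is cut at O1–C2 and C3–C4. O1, C8a, C4a and C4 of ring A form an o-quinone methide heterodiene (released from a salicyl alcohol), and C2=C3 with ring B is an electron-rich styrene. A chiral Brønsted acid catalysed oxa-[4+2] joins them and sets C2.
3. Ring A salicyl alcohol: isovanillin → Baeyer–Villiger → formylation → ether Claisen (C8 prenyl) → 7-O-MOM → reduction.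
4. Ring B styrene: 2-bromoisovanillin → demethylation → bis-MOM → Wittig → Br–Li exchange and prenylation.
5. Ring order: rings A and B are bought as arenes; ring C is the only ring formed, in step 12.

Key step: step 12

Remarks and assumptions:
- Flavan numbering is used throughout (ring B primed); prenyl = 3-methylbut-2-en-1-yl.
- The sense of induction of the chiral acid cannot be predicted for a methide without a C4 substituent. The catalyst enantiomer that the first runs show to deliver the (2S) adduct is to be used.
- 2-Bromoisovanillin (13) is taken as purchased.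

**Route**

Step 1
Reactants: 1 isovanillin
Product: 3 4-methoxybenzene-1,3-diol, via aryl formate 2 (not isolated)
Conditions: mCPBA, CH2Cl2, 0 °C → rt; NaHCO3 wash; then K2CO3 (cat.), MeOH, 0 °C
Reagents that add atoms: mCPBA, O=C(OO)c1cccc(Cl)c1
Why: Baeyer–Villiger (Dakin-type) oxidation, in which the electron-rich p-methoxyaryl group migrates to oxygen and the formate is methanolysed, so CHO is replaced by OH.

Step 2
Reactants: 3 4-methoxybenzene-1,3-diol
Product: 5 2,4-dihydroxy-5-methoxybenzaldehyde, via iminium salt 4 (not isolated)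
Conditions: POCl3, DMF, MeCN, 0 °C → rt; then H2O, 50 °C
Reagents that add atoms: N,N-dimethylformamide, CN(C)C=O; water, O
Why: Vilsmeier–Haack formylation should go to the position ortho to one hydroxyl and para to the other, since the site between the hydroxyls is hindered and the site next to OMe is meta to both.

Step 3
Reactants: 5 2,4-dihydroxy-5-methoxybenzaldehyde; 6 3-chloro-3-methylbut-1-yne
Product: 7 2-hydroxy-5-methoxy-4-[(2-methylbut-3-yn-2-yl)oxy]benzaldehyde
Conditions: DBU, CuCl2·2H2O (1 mol %), MeCN, 0 °C
Reagents that add atoms: none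
Why: Copper-catalysed propargylic etherification (via a copper allenylidene) takes the more acidic, non-chelated 4-OH, while the 2-OH stays hydrogen-bonded to the aldehyde.

Step 4
Reactants: 7 2-hydroxy-5-methoxy-4-[(2-methylbut-3-yn-2-yl)oxy]benzaldehyde
Product: 8 2-hydroxy-5-methoxy-4-[(2-methylbut-3-en-2-yl)oxy]benzaldehyde
Conditions: H2 (1 atm), Lindlar catalyst, quinoline, EtOAc, rt
Reagents that add atoms: none
Why: Lindlar semihydrogenation stops the terminal alkyne at the alkene and leaves the aldehyde untouched.

Step 5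
Reactants: 8 2-hydroxy-5-methoxy-4-[(2-methylbut-3-en-2-yl)oxy]benzaldehyde
Product: 10 2,4-dihydroxy-5-methoxy-3-(3-methylbut-2-en-1-yl)benzaldehyde, via Claisen dienone 9 (not isolated)
Conditions: PhNEt2, 140 °C
Reagents that add atoms: none
Why: Aromatic Claisen rearrangement, in which the [3,3] shift can end productively only at C3 (the other ortho carbon carries OMe) and turns the 1,1-dimethylallyl ether into a C-prenyl group before tautomerisation restores the phenol.

Step 6
Reactants: 10 2,4-dihydroxy-5-methoxy-3-(3-methylbut-2-en-1-yl)benzaldehyde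
Product: 11 2-hydroxy-5-methoxy-4-(methoxymethoxy)-3-(3-methylbut-2-en-1-yl)benzaldehyde
Conditions: MOMCl (1.1 equiv), K2CO3, acetone, 0 °C → rt
Reagents that add atoms: chloromethyl methyl ether, COCCl
Why: Williamson-type O-alkylation is selective for the 4-OH because the 2-OH is chelated to the aldehyde and much less nucleophilic.

Step 7
Reactants: 11 2-hydroxy-5-methoxy-4-(methoxymethoxy)-3-(3-methylbut-2-en-1-yl)benzaldehyde
Product: 12 6-(hydroxymethyl)-4-methoxy-3-(methoxymethoxy)-2-(3-methylbut-2-en-1-yl)phenol
Conditions: NaBH4, THF/MeOH, 0 °C; pH 7 buffer work-up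
Reagents that add atoms: none
Why: Borohydride reduction of the aldehyde; a neutral work-up and prompt use are planned because this electron-rich salicyl alcohol ionises easily with acid.

Step 8
Reactants: 13 2-bromo-3-hydroxy-4-methoxybenzaldehyde
Product: 15 2-bromo-3,4-dihydroxybenzaldehyde, via cyclic bromoborate 14 (not isolated)
Conditions: BBr3, CH2Cl2, −78 °C → rt; then H2O
Reagents that add atoms: none
Why: Lewis acid O-demethylation, in which boron held by the neighbouring phenol activates the methyl ether for SN2 attack by bromide and hydrolysis frees the catechol.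

Step 9
Reactants: 15 2-bromo-3,4-dihydroxybenzaldehyde
Product: 16 2-bromo-3,4-bis(methoxymethoxy)benzaldehyde
Conditions: MOMCl (3 equiv), K2CO3, DMF, 0 °C → rt
Reagents that add atoms: chloromethyl methyl ether, COCCl
Why: Double Williamson-type O-alkylation of the catechol; the MOM groups later serve as chelating groups for the aryllithium.

Step 10
Reactants: 16 2-bromo-3,4-bis(methoxymethoxy)benzaldehyde
Product: 17 2-bromo-1-ethenyl-3,4-bis(methoxymethoxy)benzene
Conditions: Ph3PCH3Br, KOtBu, THF, 0 °C → rt
Reagents that add atoms: methyltriphenylphosphonium bromide, C[P+](c1ccccc1)(c1ccccc1)c1ccccc1.[Br-]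
Why: Wittig methylenation of the aldehyde; MOM ethers and the aryl bromide are inert to the ylide.

Step 11
Reactants: 17 2-bromo-1-ethenyl-3,4-bis(methoxymethoxy)benzene; 18 1-bromo-3-methylbut-2-ene
Product: 20 1-ethenyl-3,4-bis(methoxymethoxy)-2-(3-methylbut-2-en-1-yl)benzene, via aryllithium 19 (not isolated)
Conditions: n-BuLi, THF, −78 °C; CuBr·SMe2 (10 mol %), then 18, −78 → 0 °C
Reagents that add atoms: none
Why: Bromine–lithium exchange outruns addition to the vinyl group and gives an aryllithium chelated by the ortho-OMOM group, and copper-catalysed allylic substitution at the unhindered CH2 end of prenyl bromide should give the linear prenyl arene.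

Step 12
Reactants: 12 6-(hydroxymethyl)-4-methoxy-3-(methoxymethoxy)-2-(3-methylbut-2-en-1-yl)phenol; 20 1-ethenyl-3,4-bis(methoxymethoxy)-2-(3-methylbut-2-en-1-yl)benzene
Product: 22 (2S)-2-[3,4-bis(methoxymethoxy)-2-(3-methylbut-2-en-1-yl)phenyl]-6-methoxy-7-(methoxymethoxy)-8-(3-methylbut-2-en-1-yl)-3,4-dihydro-2H-chromene, via o-quinone methide 21 (not isolated)
Conditions: 3,3′-bis(2,4,6-triisopropylphenyl)-H8-BINOL N-triflylphosphoramide (5 mol %, the enantiomer that gives the (2S) adduct), 20 (1.5 equiv), 5 Å MS, PhMe, −40 °C, slow addition of 12; Et3N quench at −40 °C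
Reagents that add atoms: none
Why: Proposed new method: the strong chiral acid protonates the benzylic hydroxyl of 12, water leaves with push from the ortho-OH and para-OMOM oxygens, and the o-quinone methide 21 stays protonated or hydrogen-bonded at O1 in a contact ion pair with the chiral anion; the CH2 terminus of 20 then adds to the methide carbon (C3–C4) and the C2 benzylic cation, stabilised by the 4′-OMOM oxygen, is captured by O1 (O1–C2) before it leaves the ion pair. The closest known reaction type is the chiral phosphoric acid or N-triflylphosphoramide catalysed [4+2] of 4-aryl o-quinone methides (from o-hydroxybenzhydrols) with styrenes to 2,4-diarylchromans; new here is a methide whose carbon terminus is an unsubstituted CH2, which the electron-rich ring A (7-OMOM para to C4) should make accessible from a primary alcohol. Ring C closes by an asynchronous inverse-electron-demand oxa-[4+2] cycloaddition, the six-membered ring being completed by O1 on the styrene α-carbon. C2 is the only new stereocentre and is under catalyst control: because C4 bears no substituent, the anion bound at O1 has to fix both the face of the methide and the endo or exo placement of ring B, which is why a confined 3,3′-disubstituted acid is chosen. The step needs 2-aryl regiochemistry, given by the polarity match of the nucleophilic styrene CH2 with the electrophilic C4, and chemoselectivity for the vinyl group over the three prenyl alkenes and the MOM acetals, given by the conjugated, oxygen-stabilised cation that only the styrene can form and by the low temperature; slow addition of 12 to an excess of 20 keeps the methide from alkylating its own precursor.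

Step 13
Reactants: 22 (2S)-2-[3,4-bis(methoxymethoxy)-2-(3-methylbut-2-en-1-yl)phenyl]-6-methoxy-7-(methoxymethoxy)-8-(3-methylbut-2-en-1-yl)-3,4-dihydro-2H-chromene
Product: 23 4-[(2S)-7-hydroxy-6-methoxy-8-(3-methylbut-2-en-1-yl)-3,4-dihydro-2H-chromen-2-yl]-3-(3-methylbut-2-en-1-yl)benzene-1,2-diol
Conditions: HCl (ca. 1 M, from conc. aq. HCl), MeOH/THF, rt, argon
Reagents that add atoms: none
Why: Acid-catalysed transacetalisation to methanol removes the three aryl MOM ethers; at room temperature the prenyl alkenes should not be protonated and the C2–O1 bond should not ionise, so the C2 configuration set in step 12 is kept.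

**Compound list**

1 | isovanillin (3-hydroxy-4-methoxybenzaldehyde) | COc1ccc(C=O)cc1O | starting material
2 | 3-hydroxy-4-methoxyphenyl formate | COc1ccc(OC=O)cc1O | intermediate (not isolated)
3 | 4-methoxybenzene-1,3-diol | COc1ccc(O)cc1O | intermediate
4 | N-[(2,4-dihydroxy-5-methoxyphenyl)methylidene]-N-methylmethanaminium chloride | COc1cc(C=[N+](C)C)c(O)cc1O.[Cl-] | intermediate (not isolated)
5 | 2,4-dihydroxy-5-methoxybenzaldehyde | COc1cc(C=O)c(O)cc1O | intermediate
6 | 3-chloro-3-methylbut-1-yne | CC(C)(Cl)C#C | starting material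
7 | 2-hydroxy-5-methoxy-4-[(2-methylbut-3-yn-2-yl)oxy]benzaldehyde | COc1cc(C=O)c(O)cc1OC(C)(C)C#C | intermediate
8 | 2-hydroxy-5-methoxy-4-[(2-methylbut-3-en-2-yl)oxy]benzaldehyde | COc1cc(C=O)c(O)cc1OC(C)(C)C=C | intermediate
9 | 2-hydroxy-5-methoxy-3-(3-methylbut-2-en-1-yl)-4-oxocyclohexa-1,5-diene-1-carbaldehyde | COC1=CC(C=O)=C(O)C(CC=C(C)C)C1=O | intermediate (not isolated)
10 | 2,4-dihydroxy-5-methoxy-3-(3-methylbut-2-en-1-yl)benzaldehyde | COc1cc(C=O)c(O)c(CC=C(C)C)c1O | intermediate
11 | 2-hydroxy-5-methoxy-4-(methoxymethoxy)-3-(3-methylbut-2-en-1-yl)benzaldehyde | COc1cc(C=O)c(O)c(CC=C(C)C)c1OCOC | intermediate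
12 | 6-(hydroxymethyl)-4-methoxy-3-(methoxymethoxy)-2-(3-methylbut-2-en-1-yl)phenol | COc1cc(CO)c(O)c(CC=C(C)C)c1OCOC | intermediate
13 | 2-bromo-3-hydroxy-4-methoxybenzaldehyde (2-bromoisovanillin) | COc1ccc(C=O)c(Br)c1O | starting material
14 | 2,4-dibromo-1,3,2-benzodioxaborole-5-carbaldehyde | O=Cc1ccc2OB(Br)Oc2c1Br | intermediate (not isolated)
15 | 2-bromo-3,4-dihydroxybenzaldehyde | O=Cc1ccc(O)c(O)c1Br | intermediate
16 | 2-bromo-3,4-bis(methoxymethoxy)benzaldehyde | COCOc1ccc(C=O)c(Br)c1OCOC | intermediate
17 | 2-bromo-1-ethenyl-3,4-bis(methoxymethoxy)benzene | C=Cc1ccc(OCOC)c(OCOC)c1Br | intermediate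
18 | 1-bromo-3-methylbut-2-ene (prenyl bromide) | CC(C)=CCBr | starting material
19 | [6-ethenyl-2,3-bis(methoxymethoxy)phenyl]lithium | [Li]c1c(C=C)ccc(OCOC)c1OCOC | intermediate (not isolated)
20 | 1-ethenyl-3,4-bis(methoxymethoxy)-2-(3-methylbut-2-en-1-yl)benzene | C=Cc1ccc(OCOC)c(OCOC)c1CC=C(C)C | intermediate
21 | 4-methoxy-3-(methoxymethoxy)-6-methylidene-2-(3-methylbut-2-en-1-yl)cyclohexa-2,4-dien-1-one | C=C1C=C(OC)C(OCOC)=C(CC=C(C)C)C1=O | intermediate (not isolated)
22 | (2S)-2-[3,4-bis(methoxymethoxy)-2-(3-methylbut-2-en-1-yl)phenyl]-6-methoxy-7-(methoxymethoxy)-8-(3-methylbut-2-en-1-yl)-3,4-dihydro-2H-chromene | COc1cc2c(c(CC=C(C)C)c1OCOC)O[C@H](c1ccc(OCOC)c(OCOC)c1CC=C(C)C)CC2 | intermediate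
23 | 4-[(2S)-7-hydroxy-6-methoxy-8-(3-methylbut-2-en-1-yl)-3,4-dihydro-2H-chromen-2-yl]-3-(3-methylbut-2-en-1-yl)benzene-1,2-diol | COc1cc2c(c(CC=C(C)C)c1O)O[C@H](c1ccc(O)c(O)c1CC=C(C)C)CC2 | target

**Step count**

Total: 13 steps. Longest linear sequence: 9 steps (steps 1–7, 12, 13); the ring B branch has 4 steps (8–11).

**Steps most likely to fail**

Step 12. Discrimination between the two faces of the unsubstituted methide and between endo and exo approach may be poor, which would erode the enantiomeric purity. The methide may also be consumed by Friedel–Crafts self-alkylation, by addition to a prenyl alkene, or after acid-induced loss of a MOM group.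
The fallback uses known chemistry, sets out from aldehyde 11 and styrene 20, and comes back at 22:
- Tsuji–Wacker oxidation of 20 (PdCl2, CuCl, O2, DMF/H2O) should give the methyl ketone 1-[3,4-bis(methoxymethoxy)-2-(3-methylbut-2-en-1-yl)phenyl]ethan-1-one F1.
- Claisen–Schmidt condensation of this ketone with 11 (KOH, EtOH) should give the enone (2E)-1-[3,4-bis(methoxymethoxy)-2-(3-methylbut-2-en-1-yl)phenyl]-3-[2-hydroxy-5-methoxy-4-(methoxymethoxy)-3-(3-methylbut-2-en-1-yl)phenyl]prop-2-en-1-one F2.
- Conjugate reduction with Stryker's reagent, which spares the prenyl alkenes, should give the saturated ketone 1-[3,4-bis(methoxymethoxy)-2-(3-methylbut-2-en-1-yl)phenyl]-3-[2-hydroxy-5-methoxy-4-(methoxymethoxy)-3-(3-methylbut-2-en-1-yl)phenyl]propan-1-one F3.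
- Noyori transfer hydrogenation (RuCl(p-cymene)[(R,R)-TsDPEN], HCO2H/Et3N) should give the carbinol (1R)-1-[3,4-bis(methoxymethoxy)-2-(3-methylbut-2-en-1-yl)phenyl]-3-[2-hydroxy-5-methoxy-4-(methoxymethoxy)-3-(3-methylbut-2-en-1-yl)phenyl]propan-1-ol F4.
- Intramolecular Mitsunobu etherification (PPh3, DIAD, THF, 0 °C) closes O1–C2 with inversion and should deliver (2S)-22.

Step 13. The freed ortho phenols may add to the prenyl alkenes under acid (chroman formation), and the C2–O1 benzylic ether may ionise, which would erode the enantiomeric purity or open the ring.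
The fallback sets out from 22 and comes back at 23. It avoids protic acid by a silyl relay:
- TESOTf with 2,2′-bipyridyl in CH2Cl2 at 0 °C should convert the three aryl MOM ethers into the tris-silyl ether (2S)-2-[3,4-bis(triethylsilyloxy)-2-(3-methylbut-2-en-1-yl)phenyl]-6-methoxy-8-(3-methylbut-2-en-1-yl)-7-(triethylsilyloxy)-3,4-dihydro-2H-chromene F5.
- TBAF buffered with AcOH in THF at 0 °C should then release 23.

Step 5. The tertiary allyl ether may fragment with loss of isoprene, or the ortho-prenylphenol may rearrange further or cyclise at the temperature needed.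
The fallback sets out from 5 and comes back at 10, bypassing 7 and 8. Direct nuclear prenylation of the phenoxide of 5 with prenyl bromide 18 in aqueous KOH at 0 °C → rt should alkylate C3, the only free carbon between the two oxygens. The conversion is expected to be modest, with recovery of 5 and separation of O-prenyl ethers. No new compound is made on this way (F0).

**Further compounds**

F1 | step 12 | 1-[3,4-bis(methoxymethoxy)-2-(3-methylbut-2-en-1-yl)phenyl]ethan-1-one | CC(=O)c1ccc(OCOC)c(OCOC)c1CC=C(C)C
F2 | step 12 | (2E)-1-[3,4-bis(methoxymethoxy)-2-(3-methylbut-2-en-1-yl)phenyl]-3-[2-hydroxy-5-methoxy-4-(methoxymethoxy)-3-(3-methylbut-2-en-1-yl)phenyl]prop-2-en-1-one | COc1cc(/C=C/C(=O)c2ccc(OCOC)c(OCOC)c2CC=C(C)C)c(O)c(CC=C(C)C)c1OCOC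
F3 | step 12 | 1-[3,4-bis(methoxymethoxy)-2-(3-methylbut-2-en-1-yl)phenyl]-3-[2-hydroxy-5-methoxy-4-(methoxymethoxy)-3-(3-methylbut-2-en-1-yl)phenyl]propan-1-one | COc1cc(CCC(=O)c2ccc(OCOC)c(OCOC)c2CC=C(C)C)c(O)c(CC=C(C)C)c1OCOC
F4 | step 12 | (1R)-1-[3,4-bis(methoxymethoxy)-2-(3-methylbut-2-en-1-yl)phenyl]-3-[2-hydroxy-5-methoxy-4-(methoxymethoxy)-3-(3-methylbut-2-en-1-yl)phenyl]propan-1-ol | O[C@@H](c1ccc(OCOC)c(OCOC)c1CC=C(C)C)CCc1cc(OC)c(OCOC)c(CC=C(C)C)c1O
F5 | step 13 | (2S)-2-[3,4-bis(triethylsilyloxy)-2-(3-methylbut-2-en-1-yl)phenyl]-6-methoxy-8-(3-methylbut-2-en-1-yl)-7-(triethylsilyloxy)-3,4-dihydro-2H-chromene | COc1cc2c(c(CC=C(C)C)c1O[Si](CC)(CC)CC)O[C@H](c1ccc(O[Si](CC)(CC)CC)c(O[Si](CC)(CC)CC)c1CC=C(C)C)CC2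
F0 | step 5 | none | none
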